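**First minutes.** At the earliest reading of Saturday's run, 0.333 min, X stood at 1 %; at the start none of E was in solution.

| setting | Saturday's | Tuesday's | flask |
|---|---|---|---|
| L | 1 M | 2.2 M | 1.5 M |
| E | 200 mM (held) | 200 mM (held) | 200 mM (held) |
| remark | run made earlier | run made earlier |  |
| time |  |  | 5.0 min |

| run | time / min | X / % | L / % |
|---|---|---|---|
| Saturday's | 0.333 | 1 | 97 |
| Saturday's | 1.00 | 8 | 93 |
| Saturday's | 1.50 | 16 | 84 |
| Saturday's | 2.50 | 27 | 72 |
| Saturday's | 4.00 | 42 | 56 |
| Saturday's | 5.00 | 49 | 48 |
| Saturday's | 6.00 | 57 | 40 |
| Tuesday's | 0.833 | 6 | 94 |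
| Tuesday's | 1.50 | 14 | 88 |
| Tuesday's | 2.50 | 18 | 80 |
| Tuesday's | 3.00 | 27 | 78 |
| Tuesday's | 4.00 | 33 | 66 |
| Tuesday's | 5.00 | 42 | 60 |
| Tuesday's | 6.00 | 48 | 54 |

(readings scatter by 1.5 percentage points)

- amount of X at 5.0 min, in percent of the L charged
- the change that raises the amount of X at 5.0 min, in percent of the L charged most ("none" if none brings more than 2 percentage points) (violet / amber / none)
- amount of X at 5.0 min, in percent of the L charged, after amber

- at the start none of E is in solution

- violet: doubling the transfer coefficient of E, all else as stated
- amber: doubling the saturation concentration of E, all else as stated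

**Odd pair.** Tuesday's charge was 2.20 times Saturday's. At 5.00 min Tuesday's run had lost a smaller fraction of its L, 40.0 % against 52.0 %. Yet it had lost more L, 0.880 M against 0.520 M. Neither the fraction nor the amount held constant.

**Counting turnovers.** I counted turnovers as n, the logarithm of charged over left: 0.734 on Saturday, 0.511 on Tuesday. I let each small turnover cost a fixed time plus a time growing with the L present. Summed, that gave t = a·n + b·c·f, with c the charge as a multiple of Saturday's and f the fraction gone. The two runs, with their scatter, gave b = 2.93 min and a, the turnover time at vanishing L, the reciprocal of a pseudo-first-order constant, 4.73 min.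

**My reckoning.** Interpolating 1/n in the charge gave n = 0.621 for the new flask. The rule then read 2.94 min plus 2.04 min, close to 5.0 min, so I expected X at 46.3 %. I expected violet to halve the second term and amber both, which saves more time.

**The forecast.** It stood slightly higher, at 47 %. It chose amber and gave 75 %: “Doubling E* (amber) doubles the whole rate”.

**The flask.** X reached 46.0 %. Amber gained 28 percentage points, violet 9.1 points, and amber ended at 74.2 %.

    L + J → X (k = 0.0180 L mol⁻¹ s⁻¹)
    E ⇌ J, rate k2*(csat - [J]) (kL = 0.0320 s⁻¹)

**What stood.** At the flask's L of 54 %, the rule reads 4.94 min. The same flask read at 12 min held L at 16.7 %, where the rule reads 12.1 min. In the flask at 5.00 min, the half-life of L on the path to X was 4.7 min, longer than the 0.79 min of J on that path. J then stood at 0.135 M, made 1.05 times as fast as it was used up.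

(The numbers in the tables come from a simulation for substances that don't exist; the scatter is artificial.)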